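A small charge of starting material, like Sunday's 0.080 M against 0.200 M of coupling partner, has 2.50 partners per molecule, so I follow one molecule of starting material and ask its chance of ever being coupled, taking one partner per product.

| setting | epsilon | gamma | Sunday's | Monday's | Friday's | Wednesday's |
|---|---|---|---|---|---|---|
| starting material | 0.056 M | 0.20 M | 0.080 M | 0.080 M | 0.25 M | 0.25 M |
| coupling partner | 0.20 M (fed, over 5.0 h) | 0.20 M (fed, over 5.0 h) | 0.200 M (fed, over 5.0 h) | 0.200 M (fed, over 5.0 h) | 0.200 M (fed, over 5.0 h) | 0.200 M (fed, over 5.0 h) |
| temperature | 68 °C | 84 °C | 90 °C | 60 °C | 90 °C | 60 °C |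
| remark | run made earlier; the fed solution adds 0.20 times the starting volume | run made earlier; the fed solution adds 0.20 times the starting volume | the fed solution adds 0.20 times the starting volume | the fed solution adds 0.20 times the starting volume | the fed solution adds 0.20 times the starting volume | the fed solution adds 0.20 times the starting volume |
| time |  |  | 30 h | 30 h | 30 h | 30 h |

| run | time / h | product / % | starting material / % |
|---|---|---|---|
| epsilon | 1.33 | 1 | 100 |
| epsilon | 2.00 | 1 | 102 |
| epsilon | 3.00 | 0 | 99 |
| epsilon | 5.00 | 3 | 100 |
| epsilon | 10.0 | 7 | 97 |
| epsilon | 15.0 | 7 | 92 |
| gamma | 0.833 | 0 | 98 |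
| gamma | 1.50 | 0 | 96 |
| gamma | 2.50 | 2 | 99 |
| gamma | 3.00 | 0 | 99 |
| gamma | 4.00 | 6 | 94 |
| gamma | 5.00 | 19 | 81 |

(standard deviation of a reading: 1.5 percentage points)

- every charge counts on the volume at the start, and the solution that is fed holds the whole dose

- the flasks by amount of product, in percent of the starting material charged, highest first, at 30 h (Sunday's / Monday's / Friday's / Wednesday's)
- the amount of product, in percent of the starting material charged of the flask you put first, at 30 h
- the amount of product, in percent of the starting material charged of the flask you put last, at 30 h

I read the recipes column against column. In the rows for Friday's and Wednesday's, the whole partner charge over the starting-material charge gives 80.0%; that ratio, capped at one, is the ceiling, the limit that the limiting reagent sets on product. The rows for Sunday's and Monday's give 100% and 100%, so Sunday's has the higher ceiling of the two flasks at 90 °C.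

The temperature column and the readings speak of pace, not of limit: gamma, at 84 °C, reads 19% of product at 5.00 h, while epsilon, at 68 °C, reads 7% at 15.0 h. I therefore expect the flasks at 90 °C to press their ceilings by 30 h, and I commit to Sunday's first, Friday's second, then Wednesday's, with Monday's last, since it has less starting material than Wednesday's at 60 °C.

The forecast gives Sunday's > Friday's > Wednesday's > Monday's, with 70% for the first flask and 7% for the last, and it says “the 0.25 M flask is partner-limited (80% cap)”. Its top figure stands lower than my ceiling for Sunday's, which is a limit and not a yield of my own.

The flasks give Sunday's > Friday's > Wednesday's > Monday's: Sunday's >99.9%, Friday's 80.0%, Wednesday's 66.9% and Monday's 18.8%.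

    starting material + coupling partner + released group → product + 2 released group (k = 10.2 M⁻² h⁻¹, Ea = 63.0 kJ mol⁻¹)
    starting material + coupling partner → product + released group (k = 0.00756 M⁻¹ h⁻¹, Ea = 81.0 kJ mol⁻¹)
    (constants at 60 °C)

Friday's stands at its ceiling of 80.0%, with 0% of its coupling partner and 20.0% of its starting material left at 30.0 h. Sunday's reaches >99.9% under a ceiling of 100%, with 60.0% of its partner left. Monday's, at 18.8% after 30 h, stands below its ceiling. The same flask read at 3.0 d has the same charges and so the same ceiling, 100%, and holds 90.3% of product, with 64% of its partner and 9.67% of its starting material still there.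

(The numbers in the tables come from a simulation with constants of no real substance.)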